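**Retrosynthetic overview**

- The route rests on the quaternary spiro carbon C6: it is bonded to C1 (the C=CH2 carbon) and C5 (CMe2) of ring A and lies 1,4 (para) to C9, the C(Me)Cl carbon, in ring B. This is the pattern left when the para carbon of a phenol attacks the internal carbon of a tethered terminal alkyne.
- Key disconnection: the C6–C1 bond. Ring B is the phenol ring and is present from the start; ring A is closed in step 7 by gold-catalysed ipso-cyclisation, which turns ring B into a cyclohexa-2,5-dienone.
- C6 becomes stereogenic when an ene-reductase reduces one of the two dienone alkenes. The remaining enone is taken through an enol triflate to the C8=C9 methyl alkene.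
- Endgame: C4 carbinol to ketone to vinyl bromide, anti addition of BrCl across C8=C9, then allylic oxidation at C2 to the dienone.
- The phenol precursor comes from 4-hydroxyphenylacetone by gem-dimethylation, propargylation, oxazaborolidine reduction and silylation.

Key step: step 7

Remark: one fixed numbering of the spiro[5.5]undecane core is used in names and text (C1 methylidene carbon, C4 carbinol/C–Br carbon, C5 CMe2, C6 spiro, C8 CHBr, C9 C(Me)Cl). It is assumed that a screening panel supplies an ene-reductase variant that reduces the C10=C11 alkene of 12.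

**Step 1**
Reactants: 1 1-(4-hydroxyphenyl)propan-2-one
Product: 2 1-{4-[tri(propan-2-yl)silyloxy]phenyl}propan-2-one
Conditions: i-Pr3SiCl, imidazole, DMF, rt
Reagents that add atoms: chlorotri(propan-2-yl)silane, CC(C)[Si](Cl)(C(C)C)C(C)C
Why: O-silylation of the phenol gives a bulky aryl silyl ether that withstands the enolate chemistry ahead and is later cleaved by fluoride in the presence of an alkyl silyl ether.

**Step 2**
Reactants: 2 1-{4-[tri(propan-2-yl)silyloxy]phenyl}propan-2-one; 3 iodomethane
Product: 5 3-methyl-3-{4-[tri(propan-2-yl)silyloxy]phenyl}butan-2-one, via monomethyl ketone 4 (not isolated)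
Conditions: NaH (2.2 equiv), MeI (2.5 equiv), THF, 0 °C to rt
Reagents that add atoms: iodomethane, CI
Why: Two enolate C-alkylations occur at the benzylic carbon, the more acidic α-position (aryl-stabilised enolate), and build the gem-dimethyl carbon (future C5).

**Step 3**
Reactants: 5 3-methyl-3-{4-[tri(propan-2-yl)silyloxy]phenyl}butan-2-one; 6 (3-bromoprop-1-yn-1-yl)trimethylsilane
Product: 8 2-methyl-2-{4-[tri(propan-2-yl)silyloxy]phenyl}-7-(trimethylsilyl)hept-6-yn-3-one, via lithium enolate 7 (not isolated)
Conditions: LiN(i-Pr)2 (commercial solution), THF, −78 °C; then 6, −78 to 0 °C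
Reagents that add atoms: (3-bromoprop-1-yn-1-yl)trimethylsilane, C[Si](C)(C)C#CCBr
Why: Enolate alkylation (SN2 at the propargylic bromide) at the only enolisable carbon, the methyl group; the C-silyl group blocks allene formation and alkyne deprotonation.

**Step 4**
Reactants: 8 2-methyl-2-{4-[tri(propan-2-yl)silyloxy]phenyl}-7-(trimethylsilyl)hept-6-yn-3-one
Product: 9 (3S)-2-methyl-2-{4-[tri(propan-2-yl)silyloxy]phenyl}-7-(trimethylsilyl)hept-6-yn-3-ol
Conditions: (R)-2-methyl-CBS-oxazaborolidine (10 mol %), BH3·SMe2, THF, −20 °C; MeOH quench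
Reagents that add atoms: none
Why: Corey–Bakshi–Shibata reduction, in which the (R)-catalyst distinguishes the tertiary benzylic group (large) from the CH2 chain (small) and delivers hydride to the face that gives the (S)-carbinol; the silylated alkyne is not hydroborated at this temperature.

**Step 5**
Reactants: 9 (3S)-2-methyl-2-{4-[tri(propan-2-yl)silyloxy]phenyl}-7-(trimethylsilyl)hept-6-yn-3-ol
Product: 10 tert-butyl(dimethyl){[(3S)-2-methyl-2-{4-[tri(propan-2-yl)silyloxy]phenyl}-7-(trimethylsilyl)hept-6-yn-3-yl]oxy}silane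
Conditions: t-BuMe2SiOTf, 2,6-lutidine, CH2Cl2, −78 to 0 °C
Reagents that add atoms: tert-butyldimethylsilyl trifluoromethanesulfonate, CC(C)(C)[Si](C)(C)OS(=O)(=O)C(F)(F)F
Why: Silylation with the reactive silyl triflate protects the hindered neopentylic secondary alcohol, which must stay masked until ring B no longer carries an enone.

**Step 6**
Reactants: 10 tert-butyl(dimethyl){[(3S)-2-methyl-2-{4-[tri(propan-2-yl)silyloxy]phenyl}-7-(trimethylsilyl)hept-6-yn-3-yl]oxy}silane
Product: 11 4-[(3S)-3-{[tert-butyl(dimethyl)silyl]oxy}-2-methylhept-6-yn-2-yl]phenol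
Conditions: Bu4NF (2.2 equiv), THF, 0 °C; aq NH4Cl
Reagents that add atoms: none
Why: Selective desilylation, since fluoride cleaves the aryl O–Si and alkynyl C–Si bonds far faster than the hindered secondary alkyl silyl ether next to the quaternary carbon.

**Step 7**
Reactants: 11 4-[(3S)-3-{[tert-butyl(dimethyl)silyl]oxy}-2-methylhept-6-yn-2-yl]phenol
Product: 12 (4S)-4-{[tert-butyl(dimethyl)silyl]oxy}-5,5-dimethyl-1-methylidenespiro[5.5]undeca-7,10-dien-9-one
Conditions: Ph3PAuNTf2 (5 mol %), CH2Cl2 (0.02 M), rt
Reagents that add atoms: none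
Why: Cationic monovalent gold coordinates the terminal alkyne, and the ring carbon para to the hydroxyl (the one carrying the tether) attacks the internal alkyne carbon anti to gold; loss of the phenolic proton gives the cyclohexa-2,5-dienone and protodeauration of the alkenylgold leaves the 1-methylidene group. The closest known reaction type is the gold-catalysed dearomative ipso-cyclisation of phenols onto tethered alkynes. Ring A closes in the 6-exo-dig mode by forming the C6–C1 bond, and ring B is the dearomatised phenol ring. No new stereocentre forms, because C6 carries two identical dienone arms and C4 is untouched. The step needs ipso attack to win over attack by the ring carbons ortho to the tether (seven-membered ring) and over intermolecular O–H addition; the para hydroxyl makes the ipso carbon the most nucleophilic ring position, the gem-dimethyl group at C5 folds the chain toward it (gem-dialkyl effect), and high dilution suppresses intermolecular paths. The bulky silyl ether keeps the C4 oxygen from adding to the alkyne or to the new dienone.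

**Step 8**
Reactants: 12 (4S)-4-{[tert-butyl(dimethyl)silyl]oxy}-5,5-dimethyl-1-methylidenespiro[5.5]undeca-7,10-dien-9-one
Product: 13 (4S,6S)-4-{[tert-butyl(dimethyl)silyl]oxy}-5,5-dimethyl-1-methylidenespiro[5.5]undec-7-en-9-one
Conditions: ene-reductase (Old Yellow Enzyme family, variant chosen by screening), NADP+ (cat.), glucose dehydrogenase, D-glucose, KPi buffer pH 7.5, 10% DMSO, 30 °C
Reagents that add atoms: none
Why: Flavin-dependent ene-reductase desymmetrisation of a 4,4-disubstituted cyclohexa-2,5-dienone, in which hydride goes to C11 and a proton to C10 of the alkene on the side of the C4 oxygen, so that C6 becomes the (6S) centre; because C4 is already (S), any product of the other sense is a separable diastereomer.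

**Step 9**
Reactants: 13 (4S,6S)-4-{[tert-butyl(dimethyl)silyl]oxy}-5,5-dimethyl-1-methylidenespiro[5.5]undec-7-en-9-one
Product: 15 (4S,6S)-4-{[tert-butyl(dimethyl)silyl]oxy}-5,5-dimethyl-1-methylidenespiro[5.5]undec-8-en-9-yl trifluoromethanesulfonate, via lithium enolate 14 (not isolated)
Conditions: LiBH(s-Bu)3, THF, −78 °C; then PhNTf2, −78 to 0 °C
Reagents that add atoms: N-phenylbis(trifluoromethanesulfonimide), O=S(=O)(N(c1ccccc1)S(=O)(=O)C(F)(F)F)C(F)(F)F
Why: Conjugate hydride reduction of the β-unsubstituted enone gives the enolate regiospecifically on the C8–C9 side and O-triflation traps it, so the symmetric saturated ketone, in which C6 would no longer be stereogenic, is never formed.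

**Step 10**
Reactants: 15 (4S,6S)-4-{[tert-butyl(dimethyl)silyl]oxy}-5,5-dimethyl-1-methylidenespiro[5.5]undec-8-en-9-yl trifluoromethanesulfonate; 16 chloro(methyl)zinc
Product: 17 tert-butyl(dimethyl){[(4S,6S)-5,5,9-trimethyl-1-methylidenespiro[5.5]undec-8-en-4-yl]oxy}silane
Conditions: MeZnCl, Pd(PPh3)4 (5 mol %), THF, 50 °C
Reagents that add atoms: chloro(methyl)zinc, C[Zn]Cl
Why: Negishi coupling of the alkenyl triflate (oxidative addition to zerovalent palladium, transmetallation, reductive elimination) places the methyl group on C9 without moving the alkene.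

**Step 11**
Reactants: 17 tert-butyl(dimethyl){[(4S,6S)-5,5,9-trimethyl-1-methylidenespiro[5.5]undec-8-en-4-yl]oxy}silane
Product: 18 (4S,6S)-5,5,9-trimethyl-1-methylidenespiro[5.5]undec-8-en-4-ol
Conditions: Bu4NF (3 equiv), THF, 50 °C
Reagents that add atoms: none
Why: Fluoride cleaves the hindered alkyl silyl ether, which is safe now that ring B has no enone to which the C4 alkoxide could add.

**Step 12**
Reactants: 18 (4S,6S)-5,5,9-trimethyl-1-methylidenespiro[5.5]undec-8-en-4-ol
Product: 19 (6S)-5,5,9-trimethyl-1-methylidenespiro[5.5]undec-8-en-4-one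
Conditions: Dess–Martin periodinane, CH2Cl2, 0 °C to rt
Reagents that add atoms: none
Why: Dess–Martin oxidation of the secondary alcohol gives the C4 ketone and removes the carbinol centre once it has served to make the earlier intermediates single, separable diastereomers.

**Step 13**
Reactants: 19 (6S)-5,5,9-trimethyl-1-methylidenespiro[5.5]undec-8-en-4-one
Product: 21 (6S)-5,5,9-trimethyl-1-methylidenespiro[5.5]undeca-3,8-dien-4-yl trifluoromethanesulfonate, via potassium enolate 20 (not isolated)
Conditions: KN(SiMe3)2, THF, −78 °C; then PhNTf2, −78 to 0 °C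
Reagents that add atoms: N-phenylbis(trifluoromethanesulfonimide), O=S(=O)(N(c1ccccc1)S(=O)(=O)C(F)(F)F)C(F)(F)F
Why: The ketone can enolise only toward C3 because C5 is quaternary, so deprotonation and O-triflation give the C3=C4 enol triflate as one regioisomer.

**Step 14**
Reactants: 21 (6S)-5,5,9-trimethyl-1-methylidenespiro[5.5]undeca-3,8-dien-4-yl trifluoromethanesulfonate
Product: 22 trimethyl[(6S)-5,5,9-trimethyl-1-methylidenespiro[5.5]undeca-3,8-dien-4-yl]stannane
Conditions: (Me3Sn)2, Pd(PPh3)4 (5 mol %), LiCl, dioxane, 80 °C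
Reagents that add atoms: hexamethyldistannane, C[Sn](C)(C)[Sn](C)(C)C
Why: Palladium-catalysed stannylation of the alkenyl triflate with the distannane (Stille-type coupling) turns the C4–O bond into a C4–Sn bond.

**Step 15**
Reactants: 22 trimethyl[(6S)-5,5,9-trimethyl-1-methylidenespiro[5.5]undeca-3,8-dien-4-yl]stannane
Product: 23 (6S)-4-bromo-5,5,9-trimethyl-1-methylidenespiro[5.5]undeca-3,8-diene
Conditions: NBS, CH2Cl2, 0 °C, dark
Reagents that add atoms: N-bromosuccinimide, O=C1CCC(=O)N1Br
Why: Bromodestannylation, an electrophilic ipso substitution of the alkenylstannane that is much faster than addition of Br+ to the other alkenes and keeps the double bond at C3=C4.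

**Step 16**
Reactants: 23 (6S)-4-bromo-5,5,9-trimethyl-1-methylidenespiro[5.5]undeca-3,8-diene
Product: 24 (6S,8S,9S)-4,8-dibromo-9-chloro-5,5,9-trimethyl-1-methylidenespiro[5.5]undec-3-ene
Conditions: NBS, HCl (1 M in Et2O), CH2Cl2, −78 °C
Reagents that add atoms: N-bromosuccinimide, O=C1CCC(=O)N1Br; hydrogen chloride, Cl
Why: Electrophilic anti addition of BrCl to the trisubstituted C8=C9 alkene, the most electron-rich one (the bromoalkene is deactivated, the methylidene is less substituted and neopentylic); with C5 pseudo-equatorial and C1 pseudo-axial on the ring B half-chair, Br+ should add to the face opposite C1 and chloride should open the bromonium ion at tertiary C9 from the other face (Markovnikov), which sets C8 and C9 as the (8S,9S) trans-bromochloride with bromine cis to C5.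

**Step 17**
Reactants: 24 (6S,8S,9S)-4,8-dibromo-9-chloro-5,5,9-trimethyl-1-methylidenespiro[5.5]undec-3-ene
Product: 25 (6S,8S,9S)-4,8-dibromo-9-chloro-5,5,9-trimethyl-1-methylidenespiro[5.5]undec-3-en-2-ol (both C2 epimers)
Conditions: SeO2 (20 mol %), t-BuOOH, CH2Cl2, rt
Reagents that add atoms: tert-butyl hydroperoxide, CC(C)(C)OO; selenium dioxide, O=[Se]=O
Why: Allylic oxidation with SeO2 (ene reaction, then [2,3]-sigmatropic shift) at C2, the only hydrogen-bearing position allylic to the methylidene and also allylic to the bromoalkene, with the double bond returning to the exocyclic position.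

**Step 18**
Reactants: 25 (6S,8S,9S)-4,8-dibromo-9-chloro-5,5,9-trimethyl-1-methylidenespiro[5.5]undec-3-en-2-ol
Product: 26 (6S,8S,9S)-4,8-dibromo-9-chloro-5,5,9-trimethyl-1-methylidenespiro[5.5]undec-3-en-2-one
Conditions: Dess–Martin periodinane, CH2Cl2, 0 °C
Reagents that add atoms: none
Why: Dess–Martin oxidation of the doubly allylic alcohol gives the cross-conjugated dienone; both C2 epimers converge and no stereocentre is touched.

**Compound list**

1 | 1-(4-hydroxyphenyl)propan-2-one | CC(=O)Cc1ccc(O)cc1 | starting material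
2 | 1-{4-[tri(propan-2-yl)silyloxy]phenyl}propan-2-one | CC(=O)Cc1ccc(O[Si](C(C)C)(C(C)C)C(C)C)cc1 | intermediate
3 | iodomethane | CI | starting material
4 | 3-{4-[tri(propan-2-yl)silyloxy]phenyl}butan-2-one (racemic) | CC(=O)C(C)c1ccc(O[Si](C(C)C)(C(C)C)C(C)C)cc1 | intermediate (not isolated)
5 | 3-methyl-3-{4-[tri(propan-2-yl)silyloxy]phenyl}butan-2-one | CC(=O)C(C)(C)c1ccc(O[Si](C(C)C)(C(C)C)C(C)C)cc1 | intermediate
6 | (3-bromoprop-1-yn-1-yl)trimethylsilane | C[Si](C)(C)C#CCBr | starting material
7 | lithium 3-methyl-3-{4-[tri(propan-2-yl)silyloxy]phenyl}but-1-en-2-olate | C=C(O[Li])C(C)(C)c1ccc(O[Si](C(C)C)(C(C)C)C(C)C)cc1 | intermediate (not isolated)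
8 | 2-methyl-2-{4-[tri(propan-2-yl)silyloxy]phenyl}-7-(trimethylsilyl)hept-6-yn-3-one | CC(C)[Si](Oc1ccc(cc1)C(C)(C)C(=O)CCC#C[Si](C)(C)C)(C(C)C)C(C)C | intermediate
9 | (3S)-2-methyl-2-{4-[tri(propan-2-yl)silyloxy]phenyl}-7-(trimethylsilyl)hept-6-yn-3-ol | CC(C)[Si](Oc1ccc(cc1)C(C)(C)[C@@H](O)CCC#C[Si](C)(C)C)(C(C)C)C(C)C | intermediate
10 | tert-butyl(dimethyl){[(3S)-2-methyl-2-{4-[tri(propan-2-yl)silyloxy]phenyl}-7-(trimethylsilyl)hept-6-yn-3-yl]oxy}silane | CC(C)[Si](Oc1ccc(cc1)C(C)(C)[C@@H](O[Si](C)(C)C(C)(C)C)CCC#C[Si](C)(C)C)(C(C)C)C(C)C | intermediate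
11 | 4-[(3S)-3-{[tert-butyl(dimethyl)silyl]oxy}-2-methylhept-6-yn-2-yl]phenol | Oc1ccc(cc1)C(C)(C)[C@@H](O[Si](C)(C)C(C)(C)C)CCC#C | intermediate
12 | (4S)-4-{[tert-butyl(dimethyl)silyl]oxy}-5,5-dimethyl-1-methylidenespiro[5.5]undeca-7,10-dien-9-one | C=C1CC[C@H](O[Si](C)(C)C(C)(C)C)C(C)(C)C12C=CC(=O)C=C2 | intermediate
13 | (4S,6S)-4-{[tert-butyl(dimethyl)silyl]oxy}-5,5-dimethyl-1-methylidenespiro[5.5]undec-7-en-9-one | C=C1CC[C@H](O[Si](C)(C)C(C)(C)C)C(C)(C)[C@]12CCC(=O)C=C2 | intermediate
14 | lithium (4S,6S)-4-{[tert-butyl(dimethyl)silyl]oxy}-5,5-dimethyl-1-methylidenespiro[5.5]undec-8-en-9-olate | C=C1CC[C@H](O[Si](C)(C)C(C)(C)C)C(C)(C)[C@]12CCC(O[Li])=CC2 | intermediate (not isolated)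
15 | (4S,6S)-4-{[tert-butyl(dimethyl)silyl]oxy}-5,5-dimethyl-1-methylidenespiro[5.5]undec-8-en-9-yl trifluoromethanesulfonate | C=C1CC[C@H](O[Si](C)(C)C(C)(C)C)C(C)(C)[C@]12CCC(OS(=O)(=O)C(F)(F)F)=CC2 | intermediate
16 | chloro(methyl)zinc | C[Zn]Cl | starting material
17 | tert-butyl(dimethyl){[(4S,6S)-5,5,9-trimethyl-1-methylidenespiro[5.5]undec-8-en-4-yl]oxy}silane | C=C1CC[C@H](O[Si](C)(C)C(C)(C)C)C(C)(C)[C@]12CCC(C)=CC2 | intermediate
18 | (4S,6S)-5,5,9-trimethyl-1-methylidenespiro[5.5]undec-8-en-4-ol | C=C1CC[C@H](O)C(C)(C)[C@]12CCC(C)=CC2 | intermediate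
19 | (6S)-5,5,9-trimethyl-1-methylidenespiro[5.5]undec-8-en-4-one | C=C1CCC(=O)C(C)(C)[C@]12CCC(C)=CC2 | intermediate
20 | potassium (6S)-5,5,9-trimethyl-1-methylidenespiro[5.5]undeca-3,8-dien-4-olate | C=C1CC=C(O[K])C(C)(C)[C@]12CCC(C)=CC2 | intermediate (not isolated)
21 | (6S)-5,5,9-trimethyl-1-methylidenespiro[5.5]undeca-3,8-dien-4-yl trifluoromethanesulfonate | C=C1CC=C(OS(=O)(=O)C(F)(F)F)C(C)(C)[C@]12CCC(C)=CC2 | intermediate
22 | trimethyl[(6S)-5,5,9-trimethyl-1-methylidenespiro[5.5]undeca-3,8-dien-4-yl]stannane | C=C1CC=C([Sn](C)(C)C)C(C)(C)[C@]12CCC(C)=CC2 | intermediate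
23 | (6S)-4-bromo-5,5,9-trimethyl-1-methylidenespiro[5.5]undeca-3,8-diene | C=C1CC=C(Br)C(C)(C)[C@]12CCC(C)=CC2 | intermediate
24 | (6S,8S,9S)-4,8-dibromo-9-chloro-5,5,9-trimethyl-1-methylidenespiro[5.5]undec-3-ene | C=C1CC=C(Br)C(C)(C)[C@]12CC[C@](C)(Cl)[C@@H](Br)C2 | intermediate
25 | (6S,8S,9S)-4,8-dibromo-9-chloro-5,5,9-trimethyl-1-methylidenespiro[5.5]undec-3-en-2-ol (both C2 epimers) | C=C1C(O)C=C(Br)C(C)(C)[C@]12CC[C@](C)(Cl)[C@@H](Br)C2 | intermediate
26 | (6S,8S,9S)-4,8-dibromo-9-chloro-5,5,9-trimethyl-1-methylidenespiro[5.5]undec-3-en-2-one | C=C1C(=O)C=C(Br)C(C)(C)[C@]12CC[C@](C)(Cl)[C@@H](Br)C2 | target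

**Step count**

Total steps: 18. Longest linear sequence: 18 steps (from 1).

**Steps most likely to fail**

Step 16. The trans-diaxial opening mode is not available for chloride attack at C9 on the favoured ring B conformer, so three processes may compete with the intended one: Br+ adding on the face next to C1, chloride entering at secondary C8 in the diaxial mode, or the methylidene group capturing the C9 cation across the ring. The fallback sets out from 23 and separates the two events. NBS in acetone–water at 0 °C should give the bromohydrin (6S,8S,9S)-4,8-dibromo-5,5,9-trimethyl-1-methylidenespiro[5.5]undec-3-en-9-ol F3, because water in large excess captures the bromonium ion at the tertiary carbon, and diastereomeric bromohydrins can be separated at this stage. SOCl2 in CH2Cl2 at −20 °C then replaces the tertiary hydroxyl by chloride with retention, through participation of the neighbouring bromine and internal return of chloride. The sequence comes back to the route at 24.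

Step 8. The lipophilic, crowded dienone may bind poorly to the enzyme, the two alkenes may be told apart only weakly, or the enone product may be reduced a second time. The fallback sets out from 12 and uses ligand-controlled copper hydride chemistry: Cu(OAc)2 (divalent copper, reduced in the flask to the hydride), a DTBM-SEGPHOS enantiomer chosen by trial, and PhMe2SiH in toluene at 0 °C. This should give the silyl dienol ether {[(4S,6S)-4-{[tert-butyl(dimethyl)silyl]oxy}-5,5-dimethyl-1-methylidenespiro[5.5]undeca-7,9-dien-9-yl]oxy}dimethyl(phenyl)silane F2, which is no longer an enone and is therefore protected from over-reduction. K2CO3 in MeOH releases the enone, and the sequence comes back to the route at 13.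

Step 7. The gold-activated alkyne may be hydrated or attacked by a ring carbon ortho to the tether, or the acid set free may shift the exocyclic alkene or trigger a dienone–phenol rearrangement of the spirodienone. The fallback sets out from 11 and forms the same C6–C1 bond by cross-coupling under basic conditions. Markovnikov hydrobromination of the alkyne with Et4N+ HBr2− in CH2Cl2 should give the 2-bromoalkene 4-[(3S)-6-bromo-3-{[tert-butyl(dimethyl)silyl]oxy}-2-methylhept-6-en-2-yl]phenol F1. Intramolecular ipso-alkenylation of the phenol (Pd2(dba)3 as the source of zerovalent palladium, di-tert-butyl(biphenyl-2-yl)phosphine, K2CO3, dioxane, 80 °C) then closes ring A, and the sequence comes back to the route at 12.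

**Further compounds**

F1 | step 7 | 4-[(3S)-6-bromo-3-{[tert-butyl(dimethyl)silyl]oxy}-2-methylhept-6-en-2-yl]phenol | Oc1ccc(cc1)C(C)(C)[C@@H](O[Si](C)(C)C(C)(C)C)CCC(Br)=C
F2 | step 8 | {[(4S,6S)-4-{[tert-butyl(dimethyl)silyl]oxy}-5,5-dimethyl-1-methylidenespiro[5.5]undeca-7,9-dien-9-yl]oxy}dimethyl(phenyl)silane | C=C1CC[C@H](O[Si](C)(C)C(C)(C)C)C(C)(C)[C@]12CC=C(O[Si](C)(C)c3ccccc3)C=C2
F3 | step 16 | (6S,8S,9S)-4,8-dibromo-5,5,9-trimethyl-1-methylidenespiro[5.5]undec-3-en-9-ol | C=C1CC=C(Br)C(C)(C)[C@]12CC[C@](C)(O)[C@@H](Br)C2
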